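(Readings and results were generated by integration from invented constants, noise included.)

D in the eta flask, the very flask we are asked about, stands no higher at 50.0 min than at 15.0 min: it reads 27.2% against 27.8%, a drift of 0.6 percentage points beside a scatter of 0.5 points, while E holds at 72.3%.

| setting | eta | beta | flask |
|---|---|---|---|
| E | 0.20 M | 0.40 M | 0.20 M |
| L | 0.14 M | 0.14 M | 0.140 M |
| J | 0.20 M | 0.20 M | 0.200 M |
| temperature | 35 °C | 30 °C | 35 °C |
| remark | the very flask that is asked about, followed so far | run made earlier |  |
| time |  |  | 1.0 h |

eta run (percent of the E charged)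

| time / min | D / % | E / % |
|---|---|---|
| 3.00 | 26.2 | 74.6 |
| 10.0 | 27.5 | 73.2 |
| 15.0 | 27.8 | 72.4 |
| 25.0 | 28.0 | 72.4 |
| 40.0 | 27.3 | 72.4 |
| 50.0 | 27.2 | 72.3 |

beta run (percent of the E charged)

| time / s | D / % | E / % |
|---|---|---|
| 20.0 | 6.6 | 93.8 |
| 40.0 | 10.1 | 89.0 |
| 60.0 | 14.7 | 85.8 |
| 80.0 | 16.0 | 83.6 |
| 120 | 18.5 | 82.3 |

(standard deviation of a reading: 0.5 percentage points)

- D that was removed still counts
- steps under discussion: E + L -> D; J + L -> G; L -> Q
- additions bring no volume worth counting

- Monday's: at 1.0 h add L, 50.0% of the amount charged, then wait 30 min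
- Friday's: at 1.0 h raise the temperature by 10 K, then wait 30 min
- Sunday's: change nothing and wait 30 min more
- Saturday's: at 1.0 h take out 90% of the D then present, then wait 30 min

* D, in percent of the E first charged, at 1.0 h
* the remedy with the largest gain of D, or "none" below 2 percentage points (Monday's / Friday's / Sunday's / Saturday's / none)
* D present, with what was taken out counted in, in percent of the E first charged, after Sunday's
* D present, with what was taken out counted in, in percent of the E first charged, after Saturday's

So this flask has stopped with E to spare, and we reckon with two amounts instead of times: the D it made and the L it was given. E + L -> D takes one L for each D, while J + L -> G and L -> Q take L as well. L is not read, so we infer that the stop marks the end of L, the limiting reagent. From the last four readings of the eta flask: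

[D] at the stop = 27.6% of 0.20 M = 0.0552 M

0.0552 M / 0.14 M of [L] = 39.4%

We call this ratio the D share of L. The beta flask, with twice the E and at 30 °C, reads a share of 52.9% at 120 s, so the share is not the same in these two flasks, which differ in both E and temperature.

Our reckoning for this flask is 27.6% at 1.0 h. If L is at its end, as we infer, we expect nothing from waiting or from 10 K of heat, and the listed steps run one way, so we expect D to stay at 27.6% after Sunday's and after Saturday's. Monday's adds 0.0700 M of L, and if that L goes at the same share:

gain = 39.4% × 0.0700 M / 0.20 M = 14 points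

That stands above the 2 points mark.

The forecast gives 27.6%, Monday's, 27.6% and 27.6%, in the words “Waiting therefore gives nothing, and heating acts on a flask with no L left”.

The flask gives 27.2% at 1.0 h, with L at 0%. Monday's gains 15 points against our 14 points, Friday's 0 points, and D stands at 27.2% after Sunday's and 27.2% after Saturday's.

    E + L → D (k = 0.0430 M⁻¹ s⁻¹, Ea = 50.0 kJ mol⁻¹)
    J + L → G (k = 0.0706 M⁻¹ s⁻¹, Ea = 72.0 kJ mol⁻¹)
    L → Q (k = 5.73 × 10⁻⁴ s⁻¹, Ea = 97.0 kJ mol⁻¹)
    (constants at 35 °C)

Take one more flask like this one but with 0.35 M of L, which is 1.75 equiv of L to E. Our share predicts: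

[D] = 39.4% × 0.35 M / 0.20 M = 68.9% of the E charged

That flask gives 75.5%, so its own share is 43.1%, higher than the 39.4% we carried. At 60.0 min it holds L at 0%, E at 24.5% and J at 9.91%.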